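Compound numbers 1–25 are those of the steps below. Atom numbering follows the target: C1 (aryl A = 4-hydroxy-3-methoxyphenyl, endo), O2, C3, C3a, C4 (aryl B = 3-methoxy-4-prenyloxyphenyl, exo), O5, C6, C6a. Ring A = C1–O2–C3–C3a–C6a, ring B = C4–O5–C6–C6a–C3a.

## The problem

Target 25 is an unsymmetrical 1,4-diaryl furofuran: two cis-fused tetrahydrofurans sharing C3a–C6a, with four contiguous stereocentres (1R,3aR,4S,6aR). Aryl B at C4 lies on the convex face, the position that an addition anti to an existing substituent or an equilibration provides. Aryl A at C1 lies on the concave face, the less stable arrangement. Both benzylic C–O bonds ionise readily next to electron-rich aryl groups, and ionisation at C1 turns endo into exo; C1 therefore has to be set under kinetic control and then kept away from acid and from a free para-phenoxide. The stereocentres can be relayed: C4 directs additions to a C3a=C6a alkene to the opposite face, and the resulting ring fusion offers a convex face from which C1 can be completed. The two guaiacyl rings differ only at the para oxygen, so the phenols need different masks from the start, and the prenyl ether (labile to acid, peracid, hydrogenation and ketene-type electrophiles) must enter late. The enabling feature is that ring A without O2 is a four-membered carbocycle (C1, C3, C3a, C6a): a cyclobutanone with the carbonyl at C3 and aryl A at C1 becomes ring A, at the lactone level, when one oxygen is inserted between C3 and the benzylic C1 with retention.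

## Retrosynthesis

**25 back to lactone 19** (cuts: aryl A O–Si, O2–C3, aryl B O–prenyl; C3 returned to the acid oxidation level). Phenol 25 is the desilylation product of 24. Furofuran 24 arises from diol 22 by closing O2–C3 through the primary sulfonate 23, which leaves the C1–O2 bond and the endo configuration untouched. Diol 22 is the prenyl ether made from triol 20 and bromide 21, and 20 is what hydride gives from lactone 19. Carrying aryl B as a pivalate was preferred over an allyl ether to be converted by cross-metathesis: the hydride that opens the lactone also frees the aryl B phenol, and no alkene is present in the cycloaddition or peracid steps. Aryl A keeps a triisopropylsilyl ether, so C1 is never para to a free phenol until the last step.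

**19 back to cyclobutanone 17** (cuts: C1–O2 and O2–C3). Removing O2 contracts ring A to the four-membered ketone 17, in which all four stereocentres are already present. This cut was preferred over cuts at the C–C bonds of ring A because the forward step creates no stereocentre and only has to choose which α-carbon migrates. The forward oxidation must move C1, not C3a, and must not epimerise the α-aryl ketone.

**17 back to ketone 14** (cut: C1–H). The endo aryl of 17 is the less stable epimer, so C1 is taken back to a trigonal centre: chloride 16, made from 14 through enolate 15. Hydrogen delivered to the C1 radical from the convex face places aryl A endo. Ketone 14 may therefore be any mixture at C1, which removes one stereochemical demand from the cycloaddition.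

**14 back to dihydrofuran 6 and amide 10** (cuts: C3–C3a and C1–C6a). The cyclobutanone is a [2+2] adduct of the ring B alkene 6 and a two-carbon unit carrying aryl A. A haloketene would bring the chlorine with it, but ketenes other than dichloroketene react poorly with an unactivated alkene flanked by two allylic oxygens. The keteniminium salt 12, generated from amide 10 through 11, is the stronger electrophile, and its adduct 13 hydrolyses to 14. The precursor 6 has one stereocentre and one ring. The forward step must add anti to aryl B and must place the carbonyl carbon next to C4.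

**6 back to triflate 4 and 2,3-dihydrofuran 5** (cut: C4–aryl B). An asymmetric Heck arylation sets C4 and delivers the alkene in the 2,5-position in one step from an achiral triflate. The alternatives (building the dihydrofuran from an aryl B aldehyde by asymmetric addition and ring closure) are longer.

**4 back to phenol 1; 10 back to homovanillic acid 7.** Triflate 4 comes from 1 by triflation (2), debenzylation (3) and pivaloylation; the benzyl group is removed before any benzylic ring ether exists. Amide 10 comes from 7 through imidazolide 8 and amide 9.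

## Roads not taken

**Alternative 1:** three-component assembly on a chiral butenolide.
- Cut: C1–C6a and C3a–C4.
- Forward key step: the lithiated dithiane A2 adds to the β-carbon of the menthyloxy butenolide A3 anti to the auxiliary, and the enolate is trapped by the aryl B aldehyde A4 to give A1.
- Merits: two C–C bonds in one flask, a reliable trans relationship at C3a/C6a (the one that becomes the cis ring fusion), absolute configuration from an inexpensive auxiliary, and no regiochemical question. On the last point it is better than the chosen plan.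
- Weak points: A1 contains neither ring of the target. C1 is at the ketone oxidation level and would be set by a late reduction of an open-chain aryl ketone with nothing to bias it towards the endo series. C4 depends on aldol diastereoselectivity. The dithiane has to be removed with soft electrophiles or oxidants in the presence of an allyl ether and electron-rich arenes. C6 and C3 both still need reduction, and two ring closures at benzylic carbons each need a defined stereochemical course.
- Comparison: the chosen plan has all four stereocentres in a rigid bicycle before its key step and needs four steps afterwards; this road would need roughly twice as many, with C1 decided last.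

**Alternative 2:** acetal-triggered closure of ring B.
- Cut: O5–C4 and C3a–C4.
- Forward key step: a silyl triflate exchanges the primary alcohol of the cis-dihydrofuran A6 into the acetal A7, and the oxocarbenium ion is attacked by the enol ether carbon C3a; the released alkoxy group caps C3 to give A5.
- Merits: ring B, two bonds and C4 are made in one step, C4 forms under conditions that favour the exo aryl that is wanted there, and A5 is one reduction away from the ring system. In bonds and stereocentres built per step it is better than the chosen plan, whose key step builds no stereocentre.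
- Weak points: the difficult centre is moved into A6, a cis-2-aryl-3-(hydroxymethyl)-2,3-dihydrofuran whose enantioselective synthesis is a project of its own. Both the key step and the acetal reduction expose the endo C1–O2 benzylic bond to strong Lewis acid, the very conditions under which endo becomes exo.
- Comparison: the chosen plan sets C1 by a ring-controlled hydrogen transfer and afterwards uses only peracid with buffer, hydride, base and fluoride. It pays for this with more steps and an unproven cycloaddition regiochemistry.

**Alternative 3:** carbonyl ylide cycloaddition.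
- Cut: C1–C6a and C3–C3a.
- Forward key step: fluoride-induced 1,3-elimination of the chloro silylmethyl ether A10 gives a non-stabilised carbonyl ylide, which adds across C6a=C3a of the butenolide A9 anti to aryl B and closes ring A to give A8.
- Merits: the shortest road. Ring A is formed with C3 already at the ether level, and the butenolide face selection places aryl B exo. In step count it is clearly ahead of the chosen plan.
- Weak points: the ylide is unsymmetrical and acyclic. Its aryl-bearing terminus must bond to the α-carbon C6a and the aryl group must end up endo; neither the regiochemistry nor the endo/exo choice has a control element, and the exo aryl is the likelier outcome. The ring B lactone of A8 then has to be reduced to the ether without disturbing C1.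
- Comparison: the chosen plan also carries an unproven regiochemistry (in the [2+2] of 6), so on that count the two are equal. The difference is that the chosen plan decides C1 separately, by convex-face hydrogen delivery to a ring-bound radical, and that step can be repeated or replaced.

Key step: step 10

Assumption: 4-(benzyloxy)-3-methoxyphenol (1) is taken as a catalogue compound; it is otherwise two routine steps from vanillin (O-benzylation, then peracid oxidation of the aldehyde and formate cleavage).
Assumption: the (R)-configured tert-butyl phosphinooxazoline ligand is taken to give the (S)-2-aryl-2,5-dihydrofuran, by analogy with the sense of induction of this ligand class with simple aryl triflates; should 4 behave otherwise, the mirror-image ligand is used and nothing else changes.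

## Route

Step 1
Reactants: 1 4-(benzyloxy)-3-methoxyphenol
Product: 2 4-(benzyloxy)-3-methoxyphenyl trifluoromethanesulfonate
Conditions: Tf2O, pyridine, CH2Cl2, 0 °C
Reagents that add atoms: trifluoromethanesulfonic anhydride, O=S(=O)(OS(=O)(=O)C(F)(F)F)C(F)(F)F
Why: Sulfonylation of a phenol with triflic anhydride and pyridine is a standard aryl triflate synthesis; the benzyl ether keeps the second oxygen apart, so the Heck leaving group ends up para to it.

Step 2
Reactants: 2 4-(benzyloxy)-3-methoxyphenyl trifluoromethanesulfonate
Product: 3 4-hydroxy-3-methoxyphenyl trifluoromethanesulfonate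
Conditions: H2 (1 atm), 10% Pd/C, EtOAc, rt
Reagents that add atoms: none
Why: Catalytic hydrogenolysis of an aryl benzyl ether; in a neutral medium without added base the aryl triflate is not reduced, and the benzyl group is removed here because no alkene or benzylic ring ether is present yet.

Step 3
Reactants: 3 4-hydroxy-3-methoxyphenyl trifluoromethanesulfonate
Product: 4 2-methoxy-4-(trifluoromethanesulfonyloxy)phenyl 2,2-dimethylpropanoate
Conditions: t-BuCOCl, Et3N, DMAP (cat.), CH2Cl2, 0 °C → rt
Reagents that add atoms: pivaloyl chloride, CC(C)(C)C(Cl)=O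
Why: Acylation of a phenol with an acid chloride; the pivalate has no α-hydrogen, withstands triflic anhydride, amide base, tin hydride and peracid, makes aryl B a weaker donor so that the benzylic C4–O5 bond formed in step 4 ionises less readily, and is cleaved without an extra step by LiAlH4 in step 11.

Step 4
Reactants: 4 2-methoxy-4-(trifluoromethanesulfonyloxy)phenyl 2,2-dimethylpropanoate; 5 2,3-dihydrofuran
Product: 6 2-methoxy-4-[(2S)-2,5-dihydrofuran-2-yl]phenyl 2,2-dimethylpropanoate
Conditions: Pd2(dba)3 (1.5 mol %), (R)-4-tert-butyl-2-[2-(diphenylphosphanyl)phenyl]-4,5-dihydrooxazole (6 mol %), i-Pr2NEt, 5 (5 equiv), THF, 70 °C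
Reagents that add atoms: none
Why: Asymmetric intermolecular Heck reaction: 4 adds oxidatively to zerovalent palladium, the cationic aryl–palladium complex inserts the enol ether with aryl at the oxygen-bearing carbon, and β-hydride elimination away from the new centre gives the 2,5-dihydrofuran, which the P,N ligand releases without double-bond migration; the ligand selects the face of insertion and so sets C4 (S).

Step 5
Reactants: 7 homovanillic acid
Product: 9 2-(4-hydroxy-3-methoxyphenyl)-N,N-dimethylacetamide, via acyl imidazolide 8 (not isolated)
Conditions: 1,1'-carbonyldiimidazole, THF, rt; then Me2NH (2 M in THF), rt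
Reagents that add atoms: dimethylamine, CNC; 1,1'-carbonyldiimidazole, O=C(n1ccnc1)n1ccnc1 (imidazolyl group in 8 only)
Why: Amide formation through the acyl imidazolide; the carboxylic acid reacts with the reagent much faster than the phenol, and any aryl ester or carbonate formed in passing is cleaved by the excess amine.

Step 6
Reactants: 9 2-(4-hydroxy-3-methoxyphenyl)-N,N-dimethylacetamide
Product: 10 2-[3-methoxy-4-(triisopropylsilyloxy)phenyl]-N,N-dimethylacetamide
Conditions: i-Pr3SiCl, imidazole, DMF, rt
Reagents that add atoms: chlorotriisopropylsilane, CC(C)[Si](Cl)(C(C)C)C(C)C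
Why: Silylation of a phenol with a silyl chloride and imidazole; the triisopropylsilyl ether is chosen over smaller silyl groups because it has to survive LiAlH4 (step 11) and carbonate (step 12) and still leave with fluoride at the end.

Step 7
Reactants: 10 2-[3-methoxy-4-(triisopropylsilyloxy)phenyl]-N,N-dimethylacetamide; 6 2-methoxy-4-[(2S)-2,5-dihydrofuran-2-yl]phenyl 2,2-dimethylpropanoate
Product: 14 (1R,4S,5S,7S)-4-(3-methoxy-4-pivaloyloxyphenyl)-7-(3-methoxy-4-triisopropylsilyloxyphenyl)-3-oxabicyclo[3.2.0]heptan-6-one (7-exo-aryl A epimer), via O-triflyl iminium triflate 11 (not isolated), via keteniminium triflate 12 (not isolated), via cyclobutaniminium triflate 13 (not isolated)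
Conditions: 10 (1.5 equiv), Tf2O, 2,4,6-collidine, ClCH2CH2Cl, 0 → 80 °C; then H2O, rt
Reagents that add atoms: water, O; trifluoromethanesulfonic anhydride, O=S(=O)(OS(=O)(=O)C(F)(F)F)C(F)(F)F (triflyl group and triflate counter-ion in 11 to 13 only)
Why: Keteniminium–alkene [2+2] cycloaddition (amide activation with triflic anhydride and a hindered pyridine), a stepwise polar cycloaddition that works with unactivated cyclic cis-alkenes where ketenes other than dichloroketene are too sluggish; the iminium carbon should bond to the alkene carbon next to C4 so that positive charge builds on the carbon remote from the one bearing O5 and the acyloxyaryl group, the substituted terminus C1 then closes on the less hindered carbon, and both bonds form on the face opposite aryl B, which sets C3a and C6a (cis fusion, aryl B exo); hydrolysis of 13 is expected to give mainly the exo-aryl ketone, and any endo epimer is carried along because C1 is erased in step 8.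

Step 8
Reactants: 14 (1R,4S,5S,7S)-4-(3-methoxy-4-pivaloyloxyphenyl)-7-(3-methoxy-4-triisopropylsilyloxyphenyl)-3-oxabicyclo[3.2.0]heptan-6-one
Product: 16 (1R,4S,5S,7S)-7-chloro-4-(3-methoxy-4-pivaloyloxyphenyl)-7-(3-methoxy-4-triisopropylsilyloxyphenyl)-3-oxabicyclo[3.2.0]heptan-6-one, via lithium enolate 15 (not isolated)
Conditions: LiN(SiMe3)2, THF, −78 °C; then N-chlorosuccinimide, −78 → −40 °C
Reagents that add atoms: N-chlorosuccinimide, O=C1CCC(=O)N1Cl; LiN(SiMe3)2, [Li]N([Si](C)(C)C)[Si](C)(C)C (lithium in 15 only)
Why: Electrophilic α-chlorination of a ketone enolate; only the benzylic C1–H is removed, because enolisation towards C3a would place a double bond at the ring fusion of the strained bicycle, the pivalate has no acidic hydrogen and is too hindered to be attacked at −78 °C, and either C1 epimer of 16 serves (the convex-face chloride is drawn).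

Step 9
Reactants: 16 (1R,4S,5S,7S)-7-chloro-4-(3-methoxy-4-pivaloyloxyphenyl)-7-(3-methoxy-4-triisopropylsilyloxyphenyl)-3-oxabicyclo[3.2.0]heptan-6-one
Product: 17 (1R,4S,5S,7R)-4-(3-methoxy-4-pivaloyloxyphenyl)-7-(3-methoxy-4-triisopropylsilyloxyphenyl)-3-oxabicyclo[3.2.0]heptan-6-one (7-endo-aryl A epimer)
Conditions: Bu3SnH, Et3B (cat.), air, toluene, 0 °C; used without chromatography
Reagents that add atoms: none
Why: Radical dehalogenation: chlorine abstraction gives a planar benzylic α-keto radical at C1, and the tin hydride transfers hydrogen to it from the open convex face, away from ring B, which pushes aryl A to the concave face (C1 endo); this is the established course of tin hydride reduction of 7-chloro-7-substituted bicyclo[3.2.0]heptan-6-ones, and the neutral, cold conditions should not epimerise the product.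

Step 10
Reactants: 17 (1R,4S,5S,7R)-4-(3-methoxy-4-pivaloyloxyphenyl)-7-(3-methoxy-4-triisopropylsilyloxyphenyl)-3-oxabicyclo[3.2.0]heptan-6-one
Product: 19 (1R,3aS,4S,6aR)-1-(3-methoxy-4-triisopropylsilyloxyphenyl)-4-(3-methoxy-4-pivaloyloxyphenyl)tetrahydro-1H,3H-furo[3,4-c]furan-3-one (target numbering; lactone carbonyl at C3), via Criegee adduct 18 (not isolated)
Conditions: mCPBA, NaHCO3, CH2Cl2, 0 °C
Reagents that add atoms: 3-chloroperoxybenzoic acid, OOC(=O)c1cccc(Cl)c1
Why: Baeyer–Villiger oxidation: the peracid adds to the strained carbonyl C3 to give the Criegee adduct 18, and the C1–C3 bond antiperiplanar to the O–O bond migrates to oxygen as 3-chlorobenzoate leaves, making C1–O2 and O2–C3. The closest known reaction type is the peracid oxidation of 2-arylcyclobutanones to γ-aryl-γ-butyrolactones, in which the aryl-bearing carbon migrates. Ring A is closed not by an end-to-end cyclisation but by a one-atom ring expansion, a 1,2-shift of C1 from carbon to oxygen within the four-membered ring, driven by release of cyclobutanone strain. No stereocentre is created: C1 migrates with retention, so the endo aryl A of 17 becomes the endo aryl A of 19, and C3a, C4 and C6a are spectators. The selectivity needed is migration of C1 and not of the ring-fusion carbon C3a; C1 is benzylic and carries the electron-rich silyloxyaryl group that stabilises positive charge on the migrating carbon, whereas C3a is inductively deactivated by O5 two bonds away. The second requirement, no epimerisation of the α-aryl ketone before oxidation, is met by the solid NaHCO3 buffer, the low temperature and the high rate at which cyclobutanones react. Nothing else in 17 is oxidisable under these conditions, since there is no alkene and the aryl pivalate and aryl silyl ether are inert to the peracid.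

Step 11
Reactants: 19 (1R,3aS,4S,6aR)-1-(3-methoxy-4-triisopropylsilyloxyphenyl)-4-(3-methoxy-4-pivaloyloxyphenyl)tetrahydro-1H,3H-furo[3,4-c]furan-3-one
Product: 20 4-[(2S,3R,4R)-3-(hydroxymethyl)-4-{(R)-hydroxy[3-methoxy-4-(triisopropylsilyloxy)phenyl]methyl}tetrahydrofuran-2-yl]-2-methoxyphenol
Conditions: LiAlH4, THF, 0 °C
Reagents that add atoms: none
Why: Hydride reduction of a lactone to a 1,4-diol (the acyl C3–O2 bond opens, C1–O2 stays) together with reductive cleavage of the aryl pivalate; C1 keeps its configuration as a secondary benzylic alkoxide, and the aryl triisopropylsilyl ether is stable to LiAlH4 at 0 °C.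

Step 12
Reactants: 20 4-[(2S,3R,4R)-3-(hydroxymethyl)-4-{(R)-hydroxy[3-methoxy-4-(triisopropylsilyloxy)phenyl]methyl}tetrahydrofuran-2-yl]-2-methoxyphenol; 21 1-bromo-3-methylbut-2-ene (prenyl bromide)
Product: 22 {(2S,3R,4R)-4-{(R)-hydroxy[3-methoxy-4-(triisopropylsilyloxy)phenyl]methyl}-2-[3-methoxy-4-(3-methylbut-2-enyloxy)phenyl]tetrahydrofuran-3-yl}methanol
Conditions: K2CO3, acetone, rt
Reagents that add atoms: none
Why: Williamson etherification; carbonate deprotonates only the phenol, the phenoxide displaces the primary allylic bromide, the two aliphatic hydroxyls are not alkylated and the silyl ether of aryl A is untouched, so the prenyl group enters after the peracid and hydride steps that it would not survive.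

Step 13
Reactants: 22 {(2S,3R,4R)-4-{(R)-hydroxy[3-methoxy-4-(triisopropylsilyloxy)phenyl]methyl}-2-[3-methoxy-4-(3-methylbut-2-enyloxy)phenyl]tetrahydrofuran-3-yl}methanol
Product: 24 (1R,3aR,4S,6aR)-1-(3-methoxy-4-triisopropylsilyloxyphenyl)-4-[3-methoxy-4-(3-methylbut-2-enyloxy)phenyl]tetrahydro-1H,3H-furo[3,4-c]furan, via primary mesylate 23 (not isolated)
Conditions: MsCl (1.1 equiv), Et3N, CH2Cl2, −20 °C → rt
Reagents that add atoms: methanesulfonyl chloride, CS(Cl)(=O)=O (mesyl group in 23 only)
Why: Selective sulfonylation of the primary hydroxyl followed by intramolecular Williamson closure (5-exo-tet) by the C1 hydroxyl re-forms O2–C3; the C1–O2 bond is never broken, so the endo configuration is retained, and the basic medium avoids the benzylic ionisation that would turn aryl A exo.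

Step 14
Reactants: 24 (1R,3aR,4S,6aR)-1-(3-methoxy-4-triisopropylsilyloxyphenyl)-4-[3-methoxy-4-(3-methylbut-2-enyloxy)phenyl]tetrahydro-1H,3H-furo[3,4-c]furan
Product: 25 4-[(1R,3aR,4S,6aR)-4-{3-methoxy-4-[(3-methylbut-2-en-1-yl)oxy]phenyl}tetrahydro-1H,3H-furo[3,4-c]furan-1-yl]-2-methoxyphenol
Conditions: Bu4NF, AcOH, THF, 0 °C
Reagents that add atoms: none
Why: Fluoride cleavage of an aryl silyl ether; acetic acid buffers the phenoxide so that the para-hydroxybenzylic C1–O2 bond is not opened through a quinone methide, and the prenyl ether and both ring ethers are inert.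

## Compound list

1 | 4-(benzyloxy)-3-methoxyphenol | COc1cc(O)ccc1OCc1ccccc1 | starting material
2 | 4-(benzyloxy)-3-methoxyphenyl trifluoromethanesulfonate | COc1cc(OS(=O)(=O)C(F)(F)F)ccc1OCc1ccccc1 | intermediate
3 | 4-hydroxy-3-methoxyphenyl trifluoromethanesulfonate | COc1cc(OS(=O)(=O)C(F)(F)F)ccc1O | intermediate
4 | 2-methoxy-4-(trifluoromethanesulfonyloxy)phenyl 2,2-dimethylpropanoate | COc1cc(OS(=O)(=O)C(F)(F)F)ccc1OC(=O)C(C)(C)C | intermediate
5 | 2,3-dihydrofuran | C1CC=CO1 | starting material
6 | 2-methoxy-4-[(2S)-2,5-dihydrofuran-2-yl]phenyl 2,2-dimethylpropanoate | COc1cc([C@@H]2C=CCO2)ccc1OC(=O)C(C)(C)C | intermediate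
7 | homovanillic acid, 2-(4-hydroxy-3-methoxyphenyl)acetic acid | COc1cc(CC(=O)O)ccc1O | starting material
8 | 2-(4-hydroxy-3-methoxyphenyl)-1-(imidazol-1-yl)ethanone (acyl imidazolide) | COc1cc(CC(=O)n2ccnc2)ccc1O | intermediate (not isolated)
9 | 2-(4-hydroxy-3-methoxyphenyl)-N,N-dimethylacetamide | COc1cc(CC(=O)N(C)C)ccc1O | intermediate
10 | 2-[3-methoxy-4-(triisopropylsilyloxy)phenyl]-N,N-dimethylacetamide | COc1cc(CC(=O)N(C)C)ccc1O[Si](C(C)C)(C(C)C)C(C)C | intermediate
11 | O-triflyl iminium triflate of 10 | COc1cc(CC(OS(=O)(=O)C(F)(F)F)=[N+](C)C)ccc1O[Si](C(C)C)(C(C)C)C(C)C.[O-]S(=O)(=O)C(F)(F)F | intermediate (not isolated)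
12 | aryl A keteniminium triflate | COc1cc(C=C=[N+](C)C)ccc1O[Si](C(C)C)(C(C)C)C(C)C.[O-]S(=O)(=O)C(F)(F)F | intermediate (not isolated)
13 | cyclobutaniminium triflate, the [2+2] adduct of 12 and 6 (C1 epimers, C1 left undefined) | C[N+](C)=C1C(c2ccc(O[Si](C(C)C)(C(C)C)C(C)C)c(OC)c2)[C@H]2CO[C@H](c3ccc(OC(=O)C(C)(C)C)c(OC)c3)[C@@H]12.[O-]S(=O)(=O)C(F)(F)F | intermediate (not isolated)
14 | (1R,4S,5S,7S)-4-(3-methoxy-4-pivaloyloxyphenyl)-7-(3-methoxy-4-triisopropylsilyloxyphenyl)-3-oxabicyclo[3.2.0]heptan-6-one, exo-aryl A epimer drawn | O=C1[C@H](c2ccc(O[Si](C(C)C)(C(C)C)C(C)C)c(OC)c2)[C@H]2CO[C@H](c3ccc(OC(=O)C(C)(C)C)c(OC)c3)[C@@H]12 | intermediate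
15 | lithium enolate of 14 (C1=C3 enolate) | [Li]OC1=C(c2ccc(O[Si](C(C)C)(C(C)C)C(C)C)c(OC)c2)[C@H]2CO[C@H](c3ccc(OC(=O)C(C)(C)C)c(OC)c3)[C@@H]12 | intermediate (not isolated)
16 | (1R,4S,5S,7S)-7-chloro-4-(3-methoxy-4-pivaloyloxyphenyl)-7-(3-methoxy-4-triisopropylsilyloxyphenyl)-3-oxabicyclo[3.2.0]heptan-6-one, chlorine on the convex face drawn | O=C1[C@@](Cl)(c2ccc(O[Si](C(C)C)(C(C)C)C(C)C)c(OC)c2)[C@H]2CO[C@H](c3ccc(OC(=O)C(C)(C)C)c(OC)c3)[C@@H]12 | intermediate
17 | (1R,4S,5S,7R)-4-(3-methoxy-4-pivaloyloxyphenyl)-7-(3-methoxy-4-triisopropylsilyloxyphenyl)-3-oxabicyclo[3.2.0]heptan-6-one, aryl A endo, aryl B exo | O=C1[C@@H](c2ccc(O[Si](C(C)C)(C(C)C)C(C)C)c(OC)c2)[C@H]2CO[C@H](c3ccc(OC(=O)C(C)(C)C)c(OC)c3)[C@@H]12 | intermediate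
18 | Criegee adduct of 17 and 3-chloroperoxybenzoic acid (C3 hydroxy perester, C3 undefined) | OC1(OOC(=O)c2cccc(Cl)c2)[C@@H](c2ccc(O[Si](C(C)C)(C(C)C)C(C)C)c(OC)c2)[C@H]2CO[C@H](c3ccc(OC(=O)C(C)(C)C)c(OC)c3)[C@@H]12 | intermediate (not isolated)
19 | (1R,3aS,4S,6aR)-1-(3-methoxy-4-triisopropylsilyloxyphenyl)-4-(3-methoxy-4-pivaloyloxyphenyl)tetrahydro-1H,3H-furo[3,4-c]furan-3-one (target numbering), endo,exo-diaryl furofuranone | COc1cc([C@@H]2OC(=O)[C@H]3[C@@H]2CO[C@@H]3c2ccc(OC(=O)C(C)(C)C)c(OC)c2)ccc1O[Si](C(C)C)(C(C)C)C(C)C | intermediate
20 | 4-[(2S,3R,4R)-3-(hydroxymethyl)-4-{(R)-hydroxy[3-methoxy-4-(triisopropylsilyloxy)phenyl]methyl}tetrahydrofuran-2-yl]-2-methoxyphenol | COc1cc([C@H](O)[C@H]2CO[C@H](c3ccc(O)c(OC)c3)[C@H]2CO)ccc1O[Si](C(C)C)(C(C)C)C(C)C | intermediate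
21 | 1-bromo-3-methylbut-2-ene (prenyl bromide) | CC(C)=CCBr | starting material
22 | {(2S,3R,4R)-4-{(R)-hydroxy[3-methoxy-4-(triisopropylsilyloxy)phenyl]methyl}-2-[3-methoxy-4-(3-methylbut-2-enyloxy)phenyl]tetrahydrofuran-3-yl}methanol | COc1cc([C@H](O)[C@H]2CO[C@H](c3ccc(OCC=C(C)C)c(OC)c3)[C@H]2CO)ccc1O[Si](C(C)C)(C(C)C)C(C)C | intermediate
23 | primary methanesulfonate of 22 | COc1cc([C@H](O)[C@H]2CO[C@H](c3ccc(OCC=C(C)C)c(OC)c3)[C@H]2COS(C)(=O)=O)ccc1O[Si](C(C)C)(C(C)C)C(C)C | intermediate (not isolated)
24 | (1R,3aR,4S,6aR)-1-(3-methoxy-4-triisopropylsilyloxyphenyl)-4-[3-methoxy-4-(3-methylbut-2-enyloxy)phenyl]tetrahydro-1H,3H-furo[3,4-c]furan | COc1cc([C@@H]2OC[C@H]3[C@@H]2CO[C@@H]3c2ccc(OCC=C(C)C)c(OC)c2)ccc1O[Si](C(C)C)(C(C)C)C(C)C | intermediate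
25 | 4-[(1R,3aR,4S,6aR)-4-{3-methoxy-4-[(3-methylbut-2-en-1-yl)oxy]phenyl}tetrahydro-1H,3H-furo[3,4-c]furan-1-yl]-2-methoxyphenol | COc1cc([C@@H]2OC[C@H]3[C@@H]2CO[C@@H]3c2ccc(OCC=C(C)C)c(OC)c2)ccc1O | target

## Step count and least certain steps

Total: 14 steps. Longest linear sequence: 12 steps (1 → 25 through steps 1–4 and 7–14); the amide branch (steps 5 and 6) joins at step 7.

**Step 10 (key step).** The likeliest failure is competing migration of the ring-fusion carbon C3a, which would insert the oxygen on the wrong side of the carbonyl. Partial epimerisation at C1 before oxidation is the second concern.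
Fallback, from 17 back to 19: irradiation of 17 in methanol through Pyrex over solid NaHCO3. This cleaves the C1–C3 bond on the side of the better stabilised benzylic radical; the acyl–alkyl diradical recloses through oxygen to a cyclic oxacarbene with retention at C1, and methanol adds to give the C3 methyl acetal F1 (both anomers). Aqueous acetic acid in THF would hydrolyse F1 to the lactol F2, and Ag2CO3 on Celite would oxidise F2 to 19. The photochemical ring expansion of cyclobutanones to 2-alkoxytetrahydrofurans is known, and its regiochemistry follows radical stability and not migratory aptitude.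

**Step 7.** The likeliest failure is poor regioselectivity, because the two alkene carbons of 6 differ only through the allylic aryl B; bonding of the iminium carbon at the wrong alkene carbon gives a cyclobutanone that cannot lead to the furofuran. Acid-promoted ionisation of the benzylic, allylic C4–O5 bond by the triflate medium is the second concern.
Fallback, from 7 and 6 back to 16:
- Silylation of 7 (i-Pr3SiCl, imidazole; brief K2CO3 in aqueous methanol to cleave the silyl ester) gives 2-[3-methoxy-4-(triisopropylsilyloxy)phenyl]acetic acid F3.
- The dianion (LiN(i-Pr)2, 2 equiv) is chlorinated with CCl4 to the α-chloro acid F4, and oxalyl chloride gives the acid chloride F5.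
- Slow addition of F5 to 6 and Et3N in refluxing toluene generates the aryl(chloro)ketene F6. Its fully substituted terminus is more strongly steered away from the aryl B side, and it adds under basic conditions to give 16 directly, so step 8 is not needed.
- The price is a less electrophilic partner, so the ketene precursor would be used in excess.

**Step 9.** Hydrogen transfer to the concave face, or epimerisation of the α-aryl ketone during isolation, would give the exo epimer and, after step 10, the exo,exo series.
Fallback, from 14 back to 17: the enolate 15 is regenerated from 14 with LiN(SiMe3)2 at −78 °C and quenched with a hindered proton donor (2,6-di-tert-butylphenol). Kinetic C-protonation from the convex face is a polar route to the same endo ketone that omits the chloride; no new compound is involved.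

**Step 13.** Sulfonylation or ionisation at the benzylic C1 hydroxyl, next to the electron-rich aryl A, would close the ring through a cation and scramble C1 towards exo.
Fallback, from 19 back to 24, in which ring A is never opened: i-Bu2AlH (excess, −78 °C) reduces the lactone to the lactol and cleaves the pivalate, giving the lactol phenol F7. Et3SiH with BF3·OEt2 at −78 °C removes the anomeric hydroxyl through the C3 oxocarbenium ion to give the furofuran phenol F8. Prenylation of F8 with 21 and K2CO3, as in step 12, gives 24.

## Further compounds

F1 | step 10 | C3 methyl acetal of the ring-expanded furofuran (aryl A triisopropylsilyl ether, aryl B pivalate; both anomers) | COc1cc([C@@H]2OC(OC)[C@H]3[C@@H]2CO[C@@H]3c2ccc(OC(=O)C(C)(C)C)c(OC)c2)ccc1O[Si](C(C)C)(C(C)C)C(C)C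
F2 | step 10 | C3 lactol corresponding to 19 (both anomers) | COc1cc([C@@H]2OC(O)[C@H]3[C@@H]2CO[C@@H]3c2ccc(OC(=O)C(C)(C)C)c(OC)c2)ccc1O[Si](C(C)C)(C(C)C)C(C)C
F3 | step 7 | 2-[3-methoxy-4-(triisopropylsilyloxy)phenyl]acetic acid | COc1cc(CC(=O)O)ccc1O[Si](C(C)C)(C(C)C)C(C)C
F4 | step 7 | 2-chloro-2-[3-methoxy-4-(triisopropylsilyloxy)phenyl]acetic acid (racemic) | COc1cc(C(Cl)C(=O)O)ccc1O[Si](C(C)C)(C(C)C)C(C)C
F5 | step 7 | 2-chloro-2-[3-methoxy-4-(triisopropylsilyloxy)phenyl]acetyl chloride (racemic) | COc1cc(C(Cl)C(Cl)=O)ccc1O[Si](C(C)C)(C(C)C)C(C)C
F6 | step 7 | chloro[3-methoxy-4-(triisopropylsilyloxy)phenyl]ketene (not isolated) | COc1cc(C(Cl)=C=O)ccc1O[Si](C(C)C)(C(C)C)C(C)C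
F0 | step 9 | none | none
F7 | step 13 | C3 lactol with free aryl B phenol and aryl A triisopropylsilyl ether (both anomers) | COc1cc([C@@H]2OC(O)[C@H]3[C@@H]2CO[C@@H]3c2ccc(O)c(OC)c2)ccc1O[Si](C(C)C)(C(C)C)C(C)C
F8 | step 13 | 2-methoxy-4-[(1S,3aR,4R,6aR)-4-(3-methoxy-4-triisopropylsilyloxyphenyl)tetrahydro-1H,3H-furo[3,4-c]furan-1-yl]phenol (the phenol corresponding to 24 before prenylation) | COc1cc([C@@H]2OC[C@H]3[C@@H]2CO[C@@H]3c2ccc(O)c(OC)c2)ccc1O[Si](C(C)C)(C(C)C)C(C)C
A1 | alternative 1 | trans-3-[hydroxy(4-allyloxy-3-methoxyphenyl)methyl]-4-{2-[3-methoxy-4-(triisopropylsilyloxy)phenyl]-1,3-dithian-2-yl}-5-(menthyloxy)dihydrofuran-2(3H)-one | O=C1O[C@@H](O[C@@H]2C[C@H](C)CC[C@H]2C(C)C)[C@H](C2(c3ccc(O[Si](C(C)C)(C(C)C)C(C)C)c(OC)c3)SCCCS2)[C@H]1[C@H](O)c1ccc(OCC=C)c(OC)c1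
A2 | alternative 1 | 2-[3-methoxy-4-(triisopropylsilyloxy)phenyl]-1,3-dithiane | COc1cc(C2SCCCS2)ccc1O[Si](C(C)C)(C(C)C)C(C)C
A3 | alternative 1 | (5R)-5-[(1R,2S,5R)-menthyloxy]furan-2(5H)-one | O=C1O[C@@H](O[C@@H]2C[C@H](C)CC[C@H]2C(C)C)C=C1
A4 | alternative 1 | 4-(allyloxy)-3-methoxybenzaldehyde | C=CCOc1ccc(C=O)cc1OC
A5 | alternative 2 | endo,exo-diaryl furofuran with an exo methoxy acetal at C3 (aryl A pivalate, aryl B allyl ether) | COc1cc([C@@H]2O[C@@H](OC)[C@H]3[C@@H]2CO[C@@H]3c2ccc(OCC=C)c(OC)c2)ccc1OC(=O)C(C)(C)C
A6 | alternative 2 | 4-[(2R,3R)-3-(hydroxymethyl)-2,3-dihydrofuran-2-yl]-2-methoxyphenyl 2,2-dimethylpropanoate (cis) | COc1cc([C@@H]2OC=C[C@@H]2CO)ccc1OC(=O)C(C)(C)C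
A7 | alternative 2 | 1-(allyloxy)-4-(dimethoxymethyl)-2-methoxybenzene | COC(OC)c1ccc(OCC=C)c(OC)c1
A8 | alternative 3 | endo,exo-diaryl furofuranone with the lactone carbonyl at C6 (aryl A pivalate, aryl B allyl ether) | CC(C)(C)C(=O)Oc1ccc([C@@H]2OC[C@H]3[C@@H]2C(=O)O[C@@H]3c2ccc(OCC=C)c(OC)c2)cc1OC
A9 | alternative 3 | (S)-5-[4-(allyloxy)-3-methoxyphenyl]furan-2(5H)-one | O=C1O[C@@H](C=C1)c1ccc(OCC=C)c(OC)c1
A10 | alternative 3 | 4-{chloro[(trimethylsilyl)methoxy]methyl}-2-methoxyphenyl 2,2-dimethylpropanoate (racemic) | CC(C)(C)C(=O)Oc1ccc(C(Cl)OC[Si](C)(C)C)cc1OC
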